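(The data stem from a simulated flask for an exercise; scatter was added.)

The alpha run, the earlier flask nearest to east, stood at its last reading with left-handed product at 71.2% of the charge and right-handed product at 1.6%, and I wanted to know what that ratio was worth for the next flask.

| flask | left-handed substrate | right-handed substrate | reagent | free catalyst | racemization catalyst | added ligand | remark | time |
|---|---|---|---|---|---|---|---|---|
| theta | 0.20 M | 0.20 M | 0.99 equiv | 2 mol% | 15 mol% | 3.1 mM | run made earlier |  |
| delta | 0.20 M | 0.20 M | 1.5 equiv | 2 mol% | 15 mol% | 3.1 mM | run made earlier |  |
| beta | 0.20 M | 0.20 M | 2.4 equiv | 2 mol% | 15 mol% | 3.1 mM | run made earlier |  |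
| alpha | 0.20 M | 0.20 M | 2.5 equiv | 2 mol% | 15 mol% | 3.9 mM | run made earlier |  |
| south-east | 0.20 M | 0.20 M | 0.830 equiv | 1 mol% | 15 mol% | 6.0 mM |  | 5.0 d |
| east | 0.20 M | 0.20 M | 2.50 equiv | 2 mol% | 15 mol% | 3.1 mM |  | 5.0 d |

| run | time / d | left-handed product / % | right-handed product / % |
|---|---|---|---|
| theta | 0.250 | 10.0 | 1.0 |
| theta | 0.500 | 16.6 | 0.9 |
| theta | 1.04 | 26.1 | 0.9 |
| theta | 1.67 | 31.8 | 1.1 |
| theta | 4.00 | 40.5 | 1.4 |
| delta | 0.625 | 26.2 | 0.7 |
| delta | 1.25 | 38.7 | 1.4 |
| delta | 2.00 | 47.3 | 2.0 |
| delta | 3.00 | 51.4 | 0.7 |
| delta | 4.00 | 55.5 | 1.1 |
| beta | 0.625 | 35.9 | 0.6 |
| beta | 1.25 | 50.4 | 1.7 |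
| beta | 2.00 | 59.7 | 2.1 |
| beta | 3.00 | 66.6 | 1.9 |
| beta | 4.00 | 71.6 | 2.8 |
| alpha | 0.625 | 35.4 | 1.4 |
| alpha | 1.25 | 50.1 | 1.2 |
| alpha | 2.00 | 59.5 | 1.6 |
| alpha | 3.00 | 67.3 | 2.4 |
| alpha | 4.00 | 71.2 | 1.6 |

(standard deviation of a reading: 0.5 percentage points)

- free catalyst is single-handed; left-handed substrate and right-handed substrate are mirror images of each other, charged as a racemate, each of them at the stated concentration
- no earlier run changes the charge of free catalyst; that part of a forecast is a guess

- the winner by share of left-handed product in all that became left-handed product or right-handed product; "neither" if no more than 2 percentage points parts them (south-east / east / neither)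
- share of left-handed product in all that became left-handed product or right-handed product, south-east
- share of left-handed product in all that became left-handed product or right-handed product, east

Two substrates competing for one catalyst are reckoned at the bench by the ratio of their two rates. If both products are made with the same reagent on the same catalyst, those terms cancel, and the ratio integrates in closed form: left-handed product over right-handed product equals one constant while the two substrates stand equal. I called that constant s, the selectivity factor, and read it from the last readings of the four runs, summed, as 34.6, which is a share of 97.2%. It is a loose reading, since the right-handed sum of 6.90% rests on readings each good to 0.5 percentage points, and the cancelling of the catalyst was my assumption, because no earlier run changed its charge.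

The border of the rule is the ratio of left-handed product to the 0.5 of the pool that began as left-handed substrate: past a ratio of one, racemization must refill that substrate, and if it lags, right-handed product gains. South-east, with 0.830 equiv of reagent, has room for a fraction 0.415 of the pool, under that border. Alpha, with the reagent of east, reached a ratio of 1.42, yet its share of 97.8% and the 96.2% of beta lie on either side of 97.2%. So I reckoned both flasks at 97.2%, with neither ahead.

The forecast differed, giving 94.5% for south-east and 97% for east, so east, on the ground that “If the right-handed product comes from an unselective background reaction, its share roughly doubles”.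

    free catalyst + added ligand ⇌ idle complex, settled at all times (K = 80.0 /M)
    left-handed substrate + racemization catalyst ⇌ right-handed substrate + racemization catalyst, rate k2*[racemization catalyst]*[left-handed substrate] forward; the back reaction follows from the equilibrium constant (k = 1.30 /M/h)
    reagent + free catalyst + right-handed substrate → free catalyst + right-handed product (k = 1.20 /M²/h)
    2 reagent → self-condensation product (k = 0.0200 /M/h)
    reagent + free catalyst + left-handed substrate → free catalyst + left-handed product (k = 65.0 /M²/h)

South-east gave 98.0% and east 97.3%, which are 0.70 points apart against a margin of 2 points, so the answer is neither. At 5.0 d product over product stood at 50.0 in south-east, with the substrates at 34.8% left-handed and 35.9% right-handed, and at 35.6 in east, with 10.3% and 12.0%; my reading of s was 34.6. The neighbour of south-east with 2.5 mol% of free catalyst made 36.7% of left-handed product against 28.7%, so my s put its right-handed product at 1.06% and its share at 97.2%; it held 0.790% of right-handed product, an accumulated product ratio of 46.5, and its share was 97.9%.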